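## Structural features

The target is a chroman (3,4-dihydro-2H-1-benzopyran) with a hexasubstituted benzene ring: O1 on C8a, the pyran methylene C4 on C4a, hydroxyls on C5 and C7, a methyl on C6 and the 3-phenylpropanoyl chain on C8 (chalcone numbering: pyran oxygen on C6', next to the acyl-bearing C1'). The arene is a phloroglucinol in which oxygen-bearing carbons (C5, C7, C8a) alternate with carbon-bearing ones (C4a, C6, C8). The three oxygens are electronically alike, yet the pyran must use the one that lies para to the methyl group and ortho to the ketone. The pyran ring holds a quaternary C2 (gem-dimethyl, bonded to O1), the single stereocentre C3 (secondary alcohol, S) and the benzylic C4H2; C3 has no stereogenic neighbour, so a reagent or catalyst must impose its configuration. Fragile points are the electron-rich acylphloroglucinol (oxidation, C- versus O-reactivity), the tertiary alkyl aryl ether O1–C2 (ionisable by strong acid, with reclosure onto the C5 oxygen or elimination) and the C3 hydroxyl, whose activation invites ring contraction through O1. The real difficulty is therefore the unambiguous placement of the pyran ring on a ring with three like oxygens, combined with a lone carbinol centre beside a quaternary carbon. The key step exploits two features. The C3(O)–C4H2 pair of the pyran ring is the imprint of an α-oxo carbene, made from a terminal alkyne, inserted into the aryl C4a–H bond. O1 lies on the mirror plane of the 3,5-dioxygenated 4-methylphenyl unit, so C4a and C8 are equivalent until the ring is closed.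

## Logic of the disconnections

13 ⇒ 12. The O–H bonds at C5 and C7 are traced back to two aryl acetal C–O bonds. These two phenols must be silent while the third oxygen (O1) is alkylated and while organometallic reagents are used. There is no skeletal gain, but every later cut depends on it. The forward step needs acid mild enough to leave the tertiary O1–C2 ether and C3 untouched.

12 ⇒ 9 + 10. The C8–C(=O) bond is cut. C8 is the only ring carbon of 9 that carries hydrogen, and it sits between two oxygen donors, so an aryl anion there is regiochemically unambiguous. The whole C9 side chain arrives from 10 in one convergent operation. The forward step needs metalation at C8 in the presence of the C3 hydroxyl (carried as its alkoxide) and a single addition to the acyl donor.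

9 ⇒ 8. The C3–H bond is cut, which removes the only stereocentre and leaves a prochiral ketone flanked by a quaternary carbon (C2) and a methylene (C4). The stereochemical problem becomes the choice of one enantiomer of a reduction catalyst. The forward step needs high enantioface selectivity; nothing else in 8 is reducible under the conditions.

8 ⇒ 7 (key disconnection). The C4–C4a bond is cut and the C3 carbonyl oxygen is removed, which opens the pyran ring to the achiral, monocyclic 7. In one sentence: an α-oxo gold carbene, generated by oxygen-atom transfer to the terminal alkyne of 7, closes the pyran ring at C4–C4a and delivers the C3 oxygen as a ketone. Both ortho carbons of 7 are equivalent by symmetry, so the closure cannot give a constitutional isomer, and C3 arrives at the oxidation level from which the alcohol can be set with absolute control. The forward step needs oxygen transfer to the internal alkyne carbon and carbene capture by the arene to be faster than direct hydroarylation of the alkyne.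

7 ⇒ 5 + 6. The O1–C2 bond is cut. 5 has a single free hydroxyl, para to the methyl group, so attaching the C5 unit there fixes the pyran oxygen where 13 requires it. All five carbons of the pyran appendage (C2, its two methyls, C3, C4) come from 6. The forward step needs O-alkylation at a tertiary carbon without C-alkylation or rearrangement.

5 ⇒ 3. The aryl C–O bond para to the methyl group is cut back to a C–H bond. This is the only ring C–H of 3 without an ortho substituent, so a sterically governed C–H functionalisation can find it; the gain is a 1,2,3-trisubstituted benzene. The forward step needs exclusive reaction at that position and an oxidation that tolerates the acetals (4 is not isolated).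

3 ⇒ 1 + 2. The two acetal C–O bonds are cut to give commercial 1 and 2. The forward step needs complete bis-protection.

## Other disconnections considered

Alternative 1: the route that comes to mind first cuts O1–C2 and, one step earlier, C4–C4a on the intact acylphloroglucinol. Forward: C-prenylation of 2',4',6'-trihydroxy-3'-methyldihydrochalcone A1 at its only free ring carbon to the 5'-prenyl compound A2, enantioselective epoxidation to the (S)-epoxide A3, and acid-mediated 6-endo opening by the 6'-hydroxyl.
- In A3 the epoxide chain is flanked by two hydroxyls. The one needed (6'-OH) is tied up in the hydrogen bond to the ketone, while the 4'-OH is the more acidic and more nucleophilic.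
- Closure through O4' gives the isomeric chroman, and 5-exo closure through either oxygen gives dihydrobenzofurans. Four cyclic ethers compete and the substrate offers no bias toward the right one.
- An electrophilic oxidant would have to epoxidise an alkene beside a free phloroglucinol. That calls for differentiated protection of three nearly equal hydroxyls, the very problem that the symmetry of 5 removes.
- C- versus O-prenylation costs further material.

Alternative 2: cut C4–C4a with the stereocentre already in the tether. Forward: intramolecular Friedel–Crafts opening of the terminal (S)-epoxide A4 (the 2-(oxiran-2-yl)propan-2-yl ether of 5) at its CH2 carbon (6-endo), giving 9 directly.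
- The closure has the same symmetry advantage as the chosen step.
- The stereocentre must be set on a monosubstituted alkene bearing a quaternary allylic carbon, a poor substrate class for catalytic asymmetric epoxidation.
- Semi-hydrogenation, oxidation and a resolution (or dihydroxylation and closure) are needed before the key step, at least one step more from 5 to 9.
- The allyl ether on the way is primed for aromatic Claisen rearrangement, and a Lewis acid on A4 can also trigger 5-exo attack at C3.
- Reducing a ketone with two very different flanks is the more reliable way to the same stereocentre.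

Alternative 3: cut the benzene ring itself (C4a–C8a, C5–C6 and C8–C8a). Forward: Danheiser benzannulation of 3-ethoxy-2-methylcyclobut-2-en-1-one A5 with siloxyalkyne A6, which carries the (S)-epoxide side chain, to phenol A7. The three oxygens emerge differentiated (free OH, silyl ether, ethyl ether), and the free one sits beside the side chain for pyran closure.
- It answers "which oxygen" by construction.
- A6 needs a multi-step synthesis in which an epoxide must survive ynolate chemistry and then ketene intermediates at 80–110 °C.
- The ethyl ether at C7 needs a harsh dealkylation at the end.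
- The arene pattern it builds is available from 1 by symmetry at no cost, so step economy decides against it.

Key step: step 4

Remark: the stereocentre (C5'' of the name, C3 of the chroman ring) is (S) according to the SMILES string, chroman numbering (O1, C2–C4, C4a, C5–C8, C8a) is used throughout, and 10 is treated as a catalogue reagent.

## Steps

Step 1
Reactants: 1 2-methylbenzene-1,3-diol (2-methylresorcinol); 2 chloromethyl methyl ether
Product: 3 1,3-bis(methoxymethoxy)-2-methylbenzene
Conditions: 2 (2.6 equiv), iPr2NEt (3.0 equiv), CH2Cl2, 0 °C to rt
Reagents that add atoms: chloromethyl methyl ether (2), COCCl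
Why: Williamson-type O-alkylation of both phenols by the reactive α-chloro ether, with the hindered amine taking up HCl. The two MOM acetals mask the future C5 and C7 oxygens, tolerate base, borane, organolithium and gold(I), and later direct the lithiation.

Step 2
Reactants: 3 1,3-bis(methoxymethoxy)-2-methylbenzene
Product: 5 3,5-bis(methoxymethoxy)-4-methylphenol, via aryl pinacol boronate 4 (not isolated)
Conditions: B2pin2 (1.0 equiv), [Ir(OMe)(cod)]2 (1.5 mol%), 4,4'-di-tert-butyl-2,2'-bipyridine (3 mol%), THF, 80 °C; evaporate; then 30% H2O2, aq. NaOH, THF, 0 °C to rt
Reagents that add atoms: hydrogen peroxide, OO (phenol oxygen of 5); bis(pinacolato)diboron, CC1(C)OB(OC1(C)C)B1OC(C)(C)C(C)(C)O1 (boryl group of 4 only)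
Why: Iridium-catalysed aromatic C–H borylation is sterically controlled, and C5 of 3 is the only ring C–H without an ortho substituent, so boron should enter para to the methyl group. Basic peroxide then oxidises the C–B bond of 4 (1,2-aryl shift from boron to oxygen) under conditions that spare the acetals.

Step 3
Reactants: 5 3,5-bis(methoxymethoxy)-4-methylphenol; 6 3-chloro-3-methylbut-1-yne
Product: 7 1,3-bis(methoxymethoxy)-2-methyl-5-[(2-methylbut-3-yn-2-yl)oxy]benzene
Conditions: 6 (1.5 equiv), DBU (1.6 equiv), CuCl2·2H2O (1 mol%), MeCN, 0 °C to rt
Reagents that add atoms: 3-chloro-3-methylbut-1-yne (6), CC(C)(Cl)C#C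
Why: Copper-catalysed propargylic substitution: the copper acetylide of 6 ionises to a copper allenylidene, which the phenoxide of 5 captures at the tertiary carbon. This is the standard entry to aryl 1,1-dimethylpropargyl ethers; 5 has only one free hydroxyl, so O1 is fixed para to the methyl group.

Step 4
Reactants: 7 1,3-bis(methoxymethoxy)-2-methyl-5-[(2-methylbut-3-yn-2-yl)oxy]benzene
Product: 8 5,7-bis(methoxymethoxy)-2,2,6-trimethylchroman-3-one (2H-chromen-3(4H)-one)
Conditions: Me4tBuXPhosAuNTf2 (5 mol%), 2,6-dichloropyridine N-oxide (1.3 equiv, slow addition), 1,2-dichloroethane, rt; product used promptly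
Reagents that add atoms: 2,6-dichloropyridine N-oxide, [O-][n+]1c(Cl)cccc1Cl
Why: Cationic gold(I) π-activates the terminal alkyne of 7, the N-oxide oxygen adds to the internal carbon (gold on the terminal carbon), and N–O heterolysis with loss of 2,6-dichloropyridine leaves an α-oxo gold carbene, Au=CH–C(=O)–CMe2–OAr. The electrophilic carbene carbon is attacked by the ortho carbon of the aryl ether (σ-complex), and rearomatisation with protodeauration forms the C4–C4a bond, so the pyran ring and the C3 carbonyl arise in one operation. The closest known reaction type is the gold-catalysed oxidative cyclisation of aryl propargyl ethers to chroman-3-ones, to which 7 belongs as a member with a tertiary propargylic carbon. The ring closes in a six-membered mode that is exo with respect to the Au=C bond (arene π-nucleophile onto a trigonal carbene carbon), helped by the gem-dimethyl group. No stereocentre is formed; the step delivers the prochiral C3 ketone whose flanks (quaternary C2, methylene C4) differ strongly for step 5. Oxygen transfer is regioselective because the alkyne is terminal, and the site of attack on the arene needs no control because the 3,5-bis(methoxymethoxy)-4-methylphenyl group is mirror-symmetric, with both ortho carbons equivalent and activated by an ortho and a para acetal oxygen. The chemoselectivity required is that oxidation outruns direct 6-endo hydroarylation (which would give the 2H-chromene) and a second oxidation of the carbene; the bulky biaryl phosphine, the weakly basic N-oxide added slowly and room temperature are chosen for this.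

Step 5
Reactants: 8 5,7-bis(methoxymethoxy)-2,2,6-trimethylchroman-3-one
Product: 9 (3S)-5,7-bis(methoxymethoxy)-2,2,6-trimethyl-3,4-dihydro-2H-chromen-3-ol
Conditions: (R)-2-methyl-CBS-oxazaborolidine (15 mol%), BH3·SMe2 (0.8 equiv), THF, −20 °C; then MeOH
Reagents that add atoms: none
Why: Corey–Bakshi–Shibata reduction: the ketone binds the catalyst boron with its small flank (C4 methylene) toward the catalyst and the quaternary C2 away from it, and hydride is transferred intramolecularly from the N-bound borane. With the (R)-catalyst this should give the (3S)-alcohol, the sense known for tert-alkyl methyl ketones, so C3 is set by catalyst control; acetals and the aryl ether are inert to borane at this temperature.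

Step 6
Reactants: 9 (3S)-5,7-bis(methoxymethoxy)-2,2,6-trimethyl-3,4-dihydro-2H-chromen-3-ol; 10 N-methoxy-N-methyl-3-phenylpropanamide
Product: 12 1-[(3S)-3-hydroxy-5,7-bis(methoxymethoxy)-2,2,6-trimethyl-3,4-dihydro-2H-chromen-8-yl]-3-phenylpropan-1-one, via C8-lithio lithium alkoxide 11 (not isolated)
Conditions: n-BuLi (2.3 equiv), THF, 0 °C, 1 h; then 10 (1.3 equiv), −78 °C to 0 °C; sat. aq. NH4Cl
Reagents that add atoms: N-methoxy-N-methyl-3-phenylpropanamide (10), CON(C)C(=O)CCc1ccccc1; n-butyllithium, [Li]CCCC (lithium of 11 only)
Why: Directed ortho-metalation followed by Weinreb ketone synthesis: the first equivalent of base forms the C3 alkoxide and the second removes the only aromatic hydrogen (C8–H), which lies between the ring oxygen and the C7 MOM group. Aryllithium 11 adds once to 10 because the chelated tetrahedral adduct persists until work-up; C3 is not touched and keeps its configuration.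

Step 7
Reactants: 12 1-[(3S)-3-hydroxy-5,7-bis(methoxymethoxy)-2,2,6-trimethyl-3,4-dihydro-2H-chromen-8-yl]-3-phenylpropan-1-one
Product: 13 1-[(3S)-3,5,7-trihydroxy-2,2,6-trimethyl-3,4-dihydro-2H-chromen-8-yl]-3-phenylpropan-1-one (target)
Conditions: HCl (ca. 1 M in MeOH), rt
Reagents that add atoms: none
Why: Acid-catalysed methanolysis of the two aryl MOM acetals, the methoxymethyl cation being trapped by methanol; the fully substituted ring has no free position for hydroxymethylation. Dilute acid at room temperature should stay below the threshold for ionising the O1–C2 bond, which the ortho ketone deactivates further, and C3 is not involved.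

## Compound list

1 | 2-methylbenzene-1,3-diol (2-methylresorcinol) | Cc1c(O)cccc1O | starting material
2 | chloromethyl methyl ether | COCCl | starting material
3 | 1,3-bis(methoxymethoxy)-2-methylbenzene | Cc1c(OCOC)cccc1OCOC | intermediate
4 | 2-[3,5-bis(methoxymethoxy)-4-methylphenyl]-4,4,5,5-tetramethyl-1,3,2-dioxaborolane | Cc1c(OCOC)cc(cc1OCOC)B1OC(C)(C)C(C)(C)O1 | intermediate (not isolated)
5 | 3,5-bis(methoxymethoxy)-4-methylphenol | Cc1c(OCOC)cc(O)cc1OCOC | intermediate
6 | 3-chloro-3-methylbut-1-yne | CC(C)(Cl)C#C | starting material
7 | 1,3-bis(methoxymethoxy)-2-methyl-5-[(2-methylbut-3-yn-2-yl)oxy]benzene | Cc1c(OCOC)cc(OC(C)(C)C#C)cc1OCOC | intermediate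
8 | 5,7-bis(methoxymethoxy)-2,2,6-trimethylchroman-3-one | Cc1c(OCOC)cc2OC(C)(C)C(=O)Cc2c1OCOC | intermediate
9 | (3S)-5,7-bis(methoxymethoxy)-2,2,6-trimethyl-3,4-dihydro-2H-chromen-3-ol | Cc1c(OCOC)cc2OC(C)(C)[C@@H](O)Cc2c1OCOC | intermediate
10 | N-methoxy-N-methyl-3-phenylpropanamide | CON(C)C(=O)CCc1ccccc1 | starting material
11 | lithium (3S)-8-lithio-5,7-bis(methoxymethoxy)-2,2,6-trimethyl-3,4-dihydro-2H-chromen-3-olate | Cc1c(OCOC)c([Li])c2OC(C)(C)[C@@H](O[Li])Cc2c1OCOC | intermediate (not isolated)
12 | 1-[(3S)-3-hydroxy-5,7-bis(methoxymethoxy)-2,2,6-trimethyl-3,4-dihydro-2H-chromen-8-yl]-3-phenylpropan-1-one | Cc1c(OCOC)c(C(=O)CCc3ccccc3)c2OC(C)(C)[C@@H](O)Cc2c1OCOC | intermediate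
13 | 1-[(3S)-3,5,7-trihydroxy-2,2,6-trimethyl-3,4-dihydro-2H-chromen-8-yl]-3-phenylpropan-1-one | Cc1c(O)c(C(=O)CCc3ccccc3)c2OC(C)(C)[C@@H](O)Cc2c1O | target

## Step count and least certain steps

Total step count: 7. Longest linear sequence: 7 steps (1 to 13); 10 enters in step 6.

**Step 4 (key step).** The most likely failure is that gold activates the alkyne for direct 6-endo hydroarylation by the very electron-rich ring (or a [3,3] shift) faster than the N-oxide adds, so the ring closes without oxygen transfer. A second oxidation of the carbene is the other risk. The fallback sets out from 7, returns at 9 and replaces steps 4 and 5 by turning the competing pathway into the route. Heating 7 (N,N-diethylaniline, 160 °C), or treating it with the gold catalyst without oxidant, should give 5,7-bis(methoxymethoxy)-2,2,6-trimethyl-2H-chromene F1 by propargyl Claisen rearrangement, 1,5-hydrogen shift and 6π-electrocyclisation (or by hydroarylation). Mn(salen)-catalysed (Jacobsen–Katsuki) epoxidation with the (S,S)-catalyst, buffered NaOCl and 4-phenylpyridine N-oxide at 0 °C is expected to give (3S,4S)-3,4-epoxy-5,7-bis(methoxymethoxy)-2,2,6-trimethylchroman F2, the sense usual for 2,2-dimethylchromenes. Hydrogenolysis of the benzylic C4–O bond (H2, Pd/C, EtOAc, trace Et3N) leaves the C3–O bond and its configuration and gives 9.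

**Step 5.** The risk is poor facial selectivity, from uncatalysed background reduction or from borane coordinating to the ether oxygens near C2 and blurring the large/small distinction. The fallback sets out from 8 and returns at 9. NaBH4 in MeOH gives racemic 5,7-bis(methoxymethoxy)-2,2,6-trimethylchroman-3-ol F3. A lipase (Candida antarctica lipase B, vinyl acetate, MTBE, 40 °C) is expected, by the usual preference of lipases for secondary alcohols, to acylate the (3R)-enantiomer to (3R)-5,7-bis(methoxymethoxy)-2,2,6-trimethylchroman-3-yl acetate F4. The (3S)-alcohol 9 is left behind and separated by chromatography.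

**Step 6.** The risks are incomplete or misdirected metalation (lateral deprotonation of the C6 methyl between two MOM groups, aggregation with the alkoxide) and proton transfer from the α-CH2 of 10 to the hindered aryllithium instead of addition. The fallback sets out from 9 and returns at 11. N-Bromosuccinimide in MeCN at 0 °C should brominate the only free ring position to give (3S)-8-bromo-5,7-bis(methoxymethoxy)-2,2,6-trimethylchroman-3-ol F5. n-BuLi (2.1 equiv, THF, −78 °C) then deprotonates the hydroxyl and exchanges bromine for lithium, giving 11 regiospecifically at a temperature at which addition to 10 should outrun proton transfer.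

**Step 7.** The risk is acid-promoted heterolysis of the O1–C2 bond (ring opening, then reclosure onto the C5 oxygen or elimination) competing with slow cleavage of the hindered C5 acetal. The fallback sets out from 12 and returns at 13. TMSOTf and 2,2'-bipyridyl in MeCN at 0 °C convert aryl MOM ethers into aryl trimethylsilyl ethers without free protic acid and silylate the C3 hydroxyl, giving 1-[(3S)-2,2,6-trimethyl-3,5,7-tris(trimethylsilyloxy)-3,4-dihydro-2H-chromen-8-yl]-3-phenylpropan-1-one F6. Water, then K2CO3 in MeOH at 0 °C, removes the three silyl groups and gives 13.

## Further compounds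

F1 | step 4 | 5,7-bis(methoxymethoxy)-2,2,6-trimethyl-2H-chromene | Cc1c(OCOC)cc2OC(C)(C)C=Cc2c1OCOC
F2 | step 4 | (3S,4S)-3,4-epoxy-5,7-bis(methoxymethoxy)-2,2,6-trimethylchroman | Cc1c(OCOC)cc2OC(C)(C)[C@H]3O[C@H]3c2c1OCOC
F3 | step 5 | rac-5,7-bis(methoxymethoxy)-2,2,6-trimethylchroman-3-ol | Cc1c(OCOC)cc2OC(C)(C)C(O)Cc2c1OCOC
F4 | step 5 | (3R)-5,7-bis(methoxymethoxy)-2,2,6-trimethylchroman-3-yl acetate | Cc1c(OCOC)cc2OC(C)(C)[C@H](OC(C)=O)Cc2c1OCOC
F5 | step 6 | (3S)-8-bromo-5,7-bis(methoxymethoxy)-2,2,6-trimethylchroman-3-ol | Cc1c(OCOC)c(Br)c2OC(C)(C)[C@@H](O)Cc2c1OCOC
F6 | step 7 | 1-[(3S)-2,2,6-trimethyl-3,5,7-tris(trimethylsilyloxy)-3,4-dihydro-2H-chromen-8-yl]-3-phenylpropan-1-one | Cc1c(O[Si](C)(C)C)c(C(=O)CCc3ccccc3)c2OC(C)(C)[C@@H](O[Si](C)(C)C)Cc2c1O[Si](C)(C)C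
A1 | alternative 1 | 2',4',6'-trihydroxy-3'-methyldihydrochalcone | Cc1c(O)cc(O)c(C(=O)CCc2ccccc2)c1O
A2 | alternative 1 | 2',4',6'-trihydroxy-3'-methyl-5'-(3-methylbut-2-enyl)dihydrochalcone | Cc1c(O)c(CC=C(C)C)c(O)c(C(=O)CCc2ccccc2)c1O
A3 | alternative 1 | 5'-{[(2S)-3,3-dimethyloxiran-2-yl]methyl}-2',4',6'-trihydroxy-3'-methyldihydrochalcone | Cc1c(O)c(C[C@@H]2OC2(C)C)c(O)c(C(=O)CCc2ccccc2)c1O
A4 | alternative 2 | (2S)-2-{2-[3,5-bis(methoxymethoxy)-4-methylphenoxy]propan-2-yl}oxirane | Cc1c(OCOC)cc(OC(C)(C)[C@@H]2CO2)cc1OCOC
A5 | alternative 3 | 3-ethoxy-2-methylcyclobut-2-en-1-one | CCOC1=C(C)C(=O)C1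
A6 | alternative 3 | {3-[(2S)-3,3-dimethyloxiran-2-yl]prop-1-yn-1-yl}oxy-triisopropylsilane | CC(C)[Si](OC#CC[C@@H]1OC1(C)C)(C(C)C)C(C)C
A7 | alternative 3 | 2-{[(2S)-3,3-dimethyloxiran-2-yl]methyl}-5-ethoxy-4-methyl-3-(triisopropylsilyloxy)phenol | CCOc1cc(O)c(C[C@@H]2OC2(C)C)c(O[Si](C(C)C)(C(C)C)C(C)C)c1C
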